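**Strategy.** The 7-oxabicyclo[2.2.1]heptane core is a cyclohexane (C6, C7, C8, C9, C10, C11) whose 1,4-carbons C7 and C10 share one oxygen. Everything rests on opening a cis-(10R,11S)-epoxide with a (6Z)-C6=C7 alkene held two methylenes away in an acyclic chain. Under BF3·OEt2 the alkene attacks C11 (C6–C11 bond, carbocycle) and the epoxide oxygen captures the resulting C7 cation (O–C7 bond, ether bridge), so both rings and the stereocentres C6, C7 and C11 arise in one operation. The precursor is a TES-protected epoxy-tetraene joined from (S)-linalool and nerol by B-alkyl Suzuki coupling; the C14/C15 bromochloride is installed afterwards from the remaining trisubstituted alkene.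

Key step: step 8

Locants: C1–C15 are the open-chain carbons (C1=C2 vinyl group, C3 carbinol, C6/C7/C10/C11 ring carbons, C14 bromine-bearing, C15 chlorine-bearing carbon).

Assumption: (S)-(+)-linalool of high enantiomeric purity is taken as a purchasable chiral-pool material; no later step touches C3, so its purity carries through to the target.

**Step 1**
Reactants: 1 (S)-(+)-linalool
Product: 2 (S)-linalool triethylsilyl ether
Conditions: TESOTf, 2,6-lutidine, CH2Cl2, −78 → 0 °C
Reagents that add atoms: triethylsilyl trifluoromethanesulfonate, CC[Si](CC)(CC)OS(=O)(=O)C(F)(F)F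
Why: Silyl ether protection of the hindered tertiary allylic alcohol with a silyl triflate and a hindered base is standard, and it masks the hydroxyl that would form a lactol after step 2 and trap the cation in step 8.

**Step 2**
Reactants: 2 (S)-linalool triethylsilyl ether
Product: 4 (4S)-4-methyl-4-(triethylsilyloxy)hex-5-enal, via secondary ozonide 3 (not isolated)
Conditions: O3 (1.0 equiv, Sudan Red 7B end point), pyridine (cat.), CH2Cl2, −78 °C; then PPh3, −78 °C → rt
Reagents that add atoms: ozone, [O-][O+]=O
Why: Chemoselective ozonolysis with reductive work-up should cleave only the electron-rich trisubstituted alkene, because the monosubstituted vinyl group next to the quaternary silyloxy carbon reacts far more slowly.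

**Step 3**
Reactants: 4 (4S)-4-methyl-4-(triethylsilyloxy)hex-5-enal
Product: 5 (3S,6Z)-7-iodo-3-methyl-3-(triethylsilyloxy)octa-1,6-diene
Conditions: [Ph3PEt]I, n-BuLi, THF, 0 °C; I2, −78 °C; NaN(SiMe3)2, −20 °C; then 4, −78 → −20 °C
Reagents that add atoms: ethyltriphenylphosphonium iodide, CC[P+](c1ccccc1)(c1ccccc1)c1ccccc1.[I-]; iodine, II
Why: The Stork–Zhao–Wittig iodo-olefination should give the (Z)-2-iodoalk-2-ene (iodine cis to the chain) under kinetic control, which fixes the geometry later transferred to C6=C7.

**Step 4**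
Reactants: 6 nerol
Product: 7 (2R,3S)-2,3-epoxynerol
Conditions: Ti(OiPr)4 (5 mol%), D-(−)-diethyl tartrate (7 mol%), t-BuOOH, 4 Å molecular sieves, CH2Cl2, −20 °C
Reagents that add atoms: tert-butyl hydroperoxide, CC(C)(C)OO
Why: Sharpless asymmetric epoxidation is directed by the allylic alcohol to the 2,3-alkene only, stores the Z geometry as the cis relation of the two chains, and with D-(−)-tartrate should set the (2R,3S) configuration (future C10 and C11).

**Step 5**
Reactants: 7 (2R,3S)-2,3-epoxynerol
Product: 8 (2S,3S)-3-methyl-3-(4-methylpent-3-en-1-yl)oxirane-2-carbaldehyde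
Conditions: TEMPO (10 mol%), PhI(OAc)2, CH2Cl2, rt
Reagents that add atoms: none
Why: TEMPO-catalysed (oxoammonium) oxidation of the primary alcohol should stop at the aldehyde under near-neutral conditions that leave the epoxide and the trisubstituted alkene untouched.

**Step 6**
Reactants: 8 (2S,3S)-3-methyl-3-(4-methylpent-3-en-1-yl)oxirane-2-carbaldehyde
Product: 9 (2R,3S)-2-ethenyl-3-methyl-3-(4-methylpent-3-en-1-yl)oxirane
Conditions: [Ph3PMe]Br, KN(SiMe3)2, THF, 0 °C; then 8, −78 → 0 °C
Reagents that add atoms: methyltriphenylphosphonium bromide, C[P+](c1ccccc1)(c1ccccc1)c1ccccc1.[Br-]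
Why: Wittig methylenation of the epoxy aldehyde should give the vinyl epoxide (adding C8) without disturbing either epoxide stereocentre.

**Step 7**
Reactants: 9 (2R,3S)-2-ethenyl-3-methyl-3-(4-methylpent-3-en-1-yl)oxirane; 5 (3S,6Z)-7-iodo-3-methyl-3-(triethylsilyloxy)octa-1,6-diene
Product: 11 TES-protected (6Z)-10,11-epoxy-tetraene, via B-alkyl-9-BBN borane 10 (not isolated)
Conditions: 9-BBN (1.05 equiv), THF, 0 °C → rt; then 5, Pd(dppf)Cl2 (5 mol%), AsPh3, Cs2CO3, DMF/H2O, rt
Reagents that add atoms: none
Why: Hydroboration with 9-BBN is selective for the monosubstituted alkene of 9, and B-alkyl Suzuki–Miyaura coupling with the vinyl iodide should forge C7–C8 with retention of the Z geometry.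

**Step 8**
Reactants: 11 TES-protected (6Z)-10,11-epoxy-tetraene
Product: 13 TES-protected 7-oxabicyclo[2.2.1]heptane with intact C14=C15 alkene, via C7 cation fluoroborate zwitterion 12 (not isolated)
Conditions: BF3·OEt2 (1.0 equiv), CH2Cl2, −78 °C; then aq. NaHCO3
Reagents that add atoms: none
Why: BF3 activates the epoxide, the C6=C7 alkene attacks the tertiary epoxide carbon C11 anti to the breaking C–O bond, and the tertiary C7 cation of zwitterion 12 is captured by the boron-bound C10 oxygen, after which BF3 is released; the closest known reaction type is the Lewis-acid epoxy-olefin cyclisation of 5,6-epoxy-1-alkenes (geraniolene oxide, epoxygeranyl acetate), which gives 7-oxabicyclo[2.2.1]heptanes in just this way. The carbocycle closes 6-endo with respect to both the alkene and the epoxide (C6–C11), and the tetrahydrofuran ring closes by transannular 1,4-capture of the cation (O–C7), which can only give the cis bridge. C10 is carried over from the Sharpless epoxide, C11 is set by stereospecific inversion (in the cis-epoxide this places the C12 chain exo, syn to the oxygen bridge, and the methyl endo), C6 is set by the Z alkene reacting through a chair transition state in which the C5 chain is axial and so ends endo, and C7 follows from the bridge. The step needs chair rather than boat folding and ether closure rather than proton loss or hydride shift: the chair is the usual course of epoxide-initiated olefin cyclisations, and because both chains are axial in the first-formed chair cation, the ring inversion that relieves them puts the C10 oxygen axial and directly over C7. No other nucleophile is placed to interfere, since C14=C15 could only form a four-membered ring or a secondary cation, the vinyl group is electron-poor and the tertiary silyl ether oxygen is shielded.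

**Step 9**
Reactants: 13 TES-protected 7-oxabicyclo[2.2.1]heptane with intact C14=C15 alkene
Product: 14 (14R)-14,15-epoxide
Conditions: D-fructose-derived Shi ketone (30 mol%), Oxone (2KHSO5·KHSO4·K2SO4), K2CO3, Bu4NHSO4, MeCN/dimethoxymethane/aqueous buffer pH 10.5, 0 °C
Reagents that add atoms: potassium peroxymonosulfate, [K+].[O-]S(=O)(=O)OO
Why: In the Shi asymmetric epoxidation the chiral dioxirane should attack only the electron-rich trisubstituted C14=C15 alkene, and the D-fructose-derived ketone should set (R) at C14 through its spiro transition state, under catalyst control.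

**Step 10**
Reactants: 14 (14R)-14,15-epoxide
Product: 15 (14S)-14-bromo-15-hydroxy compound
Conditions: Li2NiBr4, THF, 0 °C → rt; aqueous work-up
Reagents that add atoms: dilithium tetrabromonickelate, [Li+].[Li+].[Ni+2].[Br-].[Br-].[Br-].[Br-]
Why: Nucleophilic epoxide opening by the soft bromide of Li2NiBr4 should occur in an SN2 manner at the less substituted carbon C14, so inversion turns the (14R)-epoxide into the (14S)-bromide and leaves the tertiary alcohol at C15.

**Step 11**
Reactants: 15 (14S)-14-bromo-15-hydroxy compound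
Product: 16 TES-protected bromochloride
Conditions: 1-chloro-N,N,2-trimethylprop-1-en-1-amine (Ghosez reagent), CH2Cl2, 0 °C → rt
Reagents that add atoms: 1-chloro-N,N,2-trimethylprop-1-en-1-amine, CC(C)=C(Cl)N(C)C
Why: Deoxychlorination of the tertiary alcohol through its O-alkyl imidinium chloride should proceed with anchimeric assistance by the vicinal bromine (bromonium ion), so chloride enters at the tertiary carbon C15 and C14 keeps its configuration.

**Step 12**
Reactants: 16 TES-protected bromochloride
Product: 17 target CNP0297543.1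
Conditions: HF·pyridine, pyridine, THF, 0 °C → rt
Reagents that add atoms: none
Why: Buffered fluoride desilylation should free the tertiary allylic alcohol without ionising it or the tertiary chloride.

**Compound list**

1 | (S)-(+)-linalool, (3S)-3,7-dimethylocta-1,6-dien-3-ol | C=C[C@@](C)(O)CCC=C(C)C | starting material
2 | triethyl{[(3S)-3,7-dimethylocta-1,6-dien-3-yl]oxy}silane | C=C[C@@](C)(O[Si](CC)(CC)CC)CCC=C(C)C | intermediate
3 | secondary ozonide (not isolated), 3,3-dimethyl-5-[(3S)-3-methyl-3-(triethylsilyloxy)pent-4-en-1-yl]-1,2,4-trioxolane | C=C[C@@](C)(O[Si](CC)(CC)CC)CCC1OOC(C)(C)O1 | intermediate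
4 | (4S)-4-methyl-4-(triethylsilyloxy)hex-5-enal | C=C[C@@](C)(O[Si](CC)(CC)CC)CCC=O | intermediate
5 | (3S,6Z)-7-iodo-3-methyl-3-(triethylsilyloxy)octa-1,6-diene | C=C[C@@](C)(O[Si](CC)(CC)CC)CC/C=C(/C)I | intermediate
6 | nerol, (2Z)-3,7-dimethylocta-2,6-dien-1-ol | OC/C=C(/C)CCC=C(C)C | starting material
7 | [(2R,3S)-3-methyl-3-(4-methylpent-3-en-1-yl)oxiran-2-yl]methanol | OC[C@H]1O[C@@]1(C)CCC=C(C)C | intermediate
8 | (2S,3S)-3-methyl-3-(4-methylpent-3-en-1-yl)oxirane-2-carbaldehyde | O=C[C@H]1O[C@@]1(C)CCC=C(C)C | intermediate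
9 | (2R,3S)-2-ethenyl-3-methyl-3-(4-methylpent-3-en-1-yl)oxirane | C=C[C@H]1O[C@@]1(C)CCC=C(C)C | intermediate
10 | B-alkyl-9-BBN borane (not isolated), 9-{2-[(2R,3S)-3-methyl-3-(4-methylpent-3-en-1-yl)oxiran-2-yl]ethyl}-9-borabicyclo[3.3.1]nonane | B1(CC[C@H]3O[C@@]3(C)CCC=C(C)C)C2CCCC1CCC2 | intermediate
11 | triethyl{[(3S,6Z)-3,7-dimethyl-9-[(2R,3S)-3-methyl-3-(4-methylpent-3-en-1-yl)oxiran-2-yl]nona-1,6-dien-3-yl]oxy}silane | C=C[C@@](C)(O[Si](CC)(CC)CC)CC/C=C(/C)CC[C@H]1O[C@@]1(C)CCC=C(C)C | intermediate
12 | zwitterion (not isolated): monocyclic tertiary C7 carbocation bearing the C10–O–BF3 borate, C6/C10/C11 configured as in 13 | C=C[C@@](C)(O[Si](CC)(CC)CC)CC[C@H]1[C@](C)(CCC=C(C)C)[C@H](O[B-](F)(F)F)CC[C+]1C | intermediate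
13 | triethyl{[(3S)-5-[(1S,2S,3S,4R)-1,3-dimethyl-3-(4-methylpent-3-en-1-yl)-7-oxabicyclo[2.2.1]heptan-2-yl]-3-methylpent-1-en-3-yl]oxy}silane | C=C[C@@](C)(O[Si](CC)(CC)CC)CC[C@H]1[C@](C)(CCC=C(C)C)[C@H]2CC[C@]1(C)O2 | intermediate
14 | triethyl{[(3S)-5-[(1S,2S,3S,4R)-3-{2-[(2R)-3,3-dimethyloxiran-2-yl]ethyl}-1,3-dimethyl-7-oxabicyclo[2.2.1]heptan-2-yl]-3-methylpent-1-en-3-yl]oxy}silane | C=C[C@@](C)(O[Si](CC)(CC)CC)CC[C@H]1[C@](C)(CC[C@H]3OC3(C)C)[C@H]2CC[C@]1(C)O2 | intermediate
15 | (3S)-3-bromo-5-[(1S,2S,3S,4R)-1,3-dimethyl-2-[(3S)-3-methyl-3-(triethylsilyloxy)pent-4-en-1-yl]-7-oxabicyclo[2.2.1]heptan-3-yl]-2-methylpentan-2-ol | C=C[C@@](C)(O[Si](CC)(CC)CC)CC[C@H]1[C@](C)(CC[C@H](Br)C(C)(C)O)[C@H]2CC[C@]1(C)O2 | intermediate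
16 | triethyl{[(3S)-5-[(1S,2S,3S,4R)-3-[(3S)-3-bromo-4-chloro-4-methylpentyl]-1,3-dimethyl-7-oxabicyclo[2.2.1]heptan-2-yl]-3-methylpent-1-en-3-yl]oxy}silane | C=C[C@@](C)(O[Si](CC)(CC)CC)CC[C@H]1[C@](C)(CC[C@H](Br)C(C)(C)Cl)[C@H]2CC[C@]1(C)O2 | intermediate
17 | (3S)-5-[(1S,2S,3S,4R)-3-[(3S)-3-bromo-4-chloro-4-methylpentyl]-1,3-dimethyl-7-oxabicyclo[2.2.1]heptan-2-yl]-3-methylpent-1-en-3-ol | C=C[C@@](C)(O)CC[C@H]1[C@](C)(CC[C@H](Br)C(C)(C)Cl)[C@H]2CC[C@]1(C)O2 | target

**Step count.** Total: 12 steps. Longest linear sequence: 9 steps (nerol 6 → 17 through steps 4–12; the linalool branch through steps 1–3 and 7–12 is equally long).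

**Steps most likely to fail**

1. Step 8. The C7 cation may lose a proton, or a hydride may shift from C10 to C11 to give a ketone, before ring inversion brings the oxygen over C7; partial folding through a boat would also erode the C6 configuration. The fallback sets out from 11 and separates the two bond formations. ZrCl4 in CH2Cl2 at −78 °C, a Lewis acid under which epoxy-olefin cyclisations end by proton loss, should give the endocyclic hydroxy-olefin F1 together with its exocyclic isomer F2. Both are then closed by Brønsted-acid-catalysed transannular Markovnikov addition of the C10 hydroxyl to the ring alkene (camphorsulfonic acid, CH2Cl2, 0 °C → rt), the closure that converts terpinen-4-ol into 1,4-cineole. The fallback comes back to the route at 13.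

2. Step 10. Bromide may attack the tertiary carbon C15, or the Lewis-acidic medium may rearrange the epoxide, giving the regioisomeric bromohydrin or a ketone. The fallback sets out from 13 and bypasses steps 9 and 10 by direct bromohydroxylation of the C14=C15 alkene (NBS, THF/H2O, 0 °C). This is reliably regioselective (bromine at C14, hydroxyl at C15) but not stereoselective, so it should give 15 together with its C14 epimer F3. The two are separated by preparative HPLC, and the fallback comes back to the route at 15.

3. Step 7. The γ-epoxy alkylborate may undergo base-triggered ring-opening 1,3-elimination (cyclopropylcarbinol formation) or protodeboronation faster than it transmetalates to palladium. The fallback sets out from borane 10 and vinyl iodide 5 and reverses the polarity of the union. Oxidation of 10 with NaBO3·4H2O should give the epoxy alcohol F4, which is converted with Tf2O and 2,6-lutidine at −78 °C into the primary triflate F5. Iodine–lithium exchange on 5 (t-BuLi, 2 equiv, Et2O, −78 °C) gives the configurationally stable (Z)-alkenyllithium F6, which is alkylated by F5 at −78 °C, so that no metal sits near the epoxide. The fallback comes back to the route at 11.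

**Further compounds**

F1 | step 8 | (1R,5R,6S)-4,6-dimethyl-6-(4-methylpent-3-en-1-yl)-5-[(3S)-3-methyl-3-(triethylsilyloxy)pent-4-en-1-yl]cyclohex-3-en-1-ol (C10 hydroxyl, endocyclic C7=C8) | C=C[C@@](C)(O[Si](CC)(CC)CC)CC[C@H]1[C@](C)(CCC=C(C)C)[C@H](O)CC=C1C
F2 | step 8 | (1R,2S,3R)-2-methyl-4-methylidene-2-(4-methylpent-3-en-1-yl)-3-[(3S)-3-methyl-3-(triethylsilyloxy)pent-4-en-1-yl]cyclohexan-1-ol (exocyclic isomer of F1) | C=C[C@@](C)(O[Si](CC)(CC)CC)CC[C@H]1[C@](C)(CCC=C(C)C)[C@H](O)CCC1=C
F3 | step 10 | (3R)-3-bromo-5-[(1S,2S,3S,4R)-1,3-dimethyl-2-[(3S)-3-methyl-3-(triethylsilyloxy)pent-4-en-1-yl]-7-oxabicyclo[2.2.1]heptan-3-yl]-2-methylpentan-2-ol (C14 epimer of 15) | C=C[C@@](C)(O[Si](CC)(CC)CC)CC[C@H]1[C@](C)(CC[C@@H](Br)C(C)(C)O)[C@H]2CC[C@]1(C)O2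
F4 | step 7 | 2-[(2R,3S)-3-methyl-3-(4-methylpent-3-en-1-yl)oxiran-2-yl]ethan-1-ol | OCC[C@H]1O[C@@]1(C)CCC=C(C)C
F5 | step 7 | 2-[(2R,3S)-3-methyl-3-(4-methylpent-3-en-1-yl)oxiran-2-yl]ethyl trifluoromethanesulfonate | FC(F)(F)S(=O)(=O)OCC[C@H]1O[C@@]1(C)CCC=C(C)C
F6 | step 7 | [(2E,6S)-6-methyl-6-(triethylsilyloxy)octa-2,7-dien-2-yl]lithium (lithium in place of the iodine of 5, geometry retained) | C=C[C@@](C)(O[Si](CC)(CC)CC)CC/C=C(/C)[Li]
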